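Two orders are asked of this flask, and I reckon both from how much Z still stands at the moment I look.

| setting | autumn | dusk | flask |
|---|---|---|---|
| L | 16 mM | 16 mM | 16 mM |
| X | 16 mM | 16 mM | 16 mM |
| Z | 12 mM | 26 mM | 17.6 mM |
| G | 59 µM | 59 µM | 59 µM |
| remark | run made earlier | run made earlier |  |

- autumn (time / min: J / %, L / %): 0.200: 5.9, 43.3; 0.667: 10.1, 40.8; 1.00: 10.2, 40.4; 1.50: 10.7, 38.6; 2.50: 9.9, 39.5; 3.00: 10.0, 39.7; 4.00: 11.2, 38.3
- dusk (time / min: J / %, L / %): 0.500: 18.7, 29.7; 1.00: 21.3, 30.6; 1.50: 21.4, 29.7; 2.50: 20.9, 28.8; 3.00: 18.4, 30.1; 4.00: 20.6, 31.2

(scatter of a reading: 1 percentage point)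

1. apparent order in G when 10% of the L and X together are converted (percent change of the rate of making J for one percent more G charged)
2. apparent order in Z when 10% of the L and X together are converted (percent change of the rate of making J for one percent more Z charged)

- G is single-handed; L and X are mirror images of each other, charged as a racemate, each of them at the stated concentration
- no earlier run changes the charge of G; that part of a forecast is a guess

First setting, Z. By hand, the rate follows the Z present, and at a fixed conversion that is the charge less what was spent getting there. So while a fixed share of Z turns into product, the order in Z is one over (one minus the spent share), the spent share being the conversion looked at over the final conversion. The runs give the final J. The readings of J level off near 10.3% in autumn and 20.5% in dusk, while L still reads 31.2% in dusk, so I take Z as the limiting reagent. Per Z charged, that is 27.6% and 25.3% as J, about a quarter at both charges. I keep the mean, 26.4%, as the yield of J on Z.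

For the flask this gives a final J of 14.5%. What X makes is unseen. If X makes nothing, the order at 10% is 3.20; if X keeps pace with L, it is 1.52. I commit to their geometric mean, 2.21.

Second setting, G, which no run turns, so this is a guess. By hand, the rate follows G directly. If Z also vanishes by a path of its own, more G raises the final conversion and leaves more Z at the look, which adds the excess of the Z order over one, scaled by one minus the yield. That gives me 1.89.

The forecast says 1.4 (1.15 to 2) for Z and 1.35 (1 to 1.9) for G, both lower than mine. Its words on X are: “Assuming X reacts at a similar or somewhat faster rate”.

    Z → Q (k = 0.0570 s⁻¹)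
    G → D (k = 1.80 × 10⁻⁵ s⁻¹)
    Z + G + L → G + J (k = 27000 M⁻² s⁻¹)
    Z + G + X → G + E (k = 3400 M⁻² s⁻¹)

The simulated flask gives 2.4 in Z and 1.9 in G. After 4.00 min it holds 2.11% of E, less than its 14.5% of J, with 47.9% of X standing. Adding that E to the final J from my yield puts the spent share at 60.1% and the order in Z at 2.50, beside the simulated 2.4.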